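Of three flasks with the same charge and the same time, differing in temperature, which keeps the largest share of its finished material as double product rather than isomer?

| setting | green | violet | midnight | noon | dawn |
|---|---|---|---|---|---|
| substrate | 0.094 M | 0.094 M | 0.094 M | 0.094 M | 0.094 M |
| reagent | 0.60 equiv | 2.4 equiv | 1.20 equiv | 1.20 equiv | 1.20 equiv |
| temperature | 60 °C | 82 °C | 70 °C | 50 °C | 90 °C |
| remark | run made earlier | run made earlier |  |  |  |
| time |  |  | 4.0 min | 4.0 min | 4.0 min |

- green (time / min: double product / %, isomer of the product / %, substrate / %): 0.833: 0.4, 0, 91.2; 1.50: 1.9, 0.1, 85.3; 2.00: 3.1, 0.2, 82.2; 3.00: 6.4, 0, 78.0; 4.00: 7.9, 0.2, 73.0; 5.00: 9.2, 0.8, 69.3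
- violet (time / s: double product / %, isomer of the product / %, substrate / %): 10.0: 5.3, 0.1, 80.7; 15.0: 9.9, 0.6, 75.2; 30.0: 24.8, 1.0, 57.8; 40.0: 32.1, 1.4, 51.2; 60.0: 44.0, 3.2, 39.2; 80.0: 52.2, 4.7, 31.9; 90.0: 55.5, 5.3, 27.9

(standard deviation of a reading: 0.5 percentage points)

- the flask that comes out highest in share of double product in all that became double product or isomer of the product, or "all alike" when all lie within 1.5 percentage points (midnight / noon / dawn / all alike)
- share of double product in all that became double product or isomer of the product, midnight
- share of double product in all that became double product or isomer of the product, noon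
- share of double product in all that became double product or isomer of the product, dawn

- the analysis behind the earlier runs scatters by 0.5 percentage points, standard deviation

The readings don't close. In the violet run at 90.0 s, substrate, double product and isomer add up to 88.7%, so I take the gap to be single product. Single product has paid one reagent, and double product and its isomer have paid two. So the reagent spent, per substrate charged, is the substrate gone plus double product plus isomer, and the unseen single product drops out of the sum.

Dividing that by the substrate gone, violet gives 1.84 equivalents: I call this the reagent price. But violet at 30.0 s reads 1.61, so the price climbs as the violet run proceeds.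

The new flasks carry 1.20 equiv, less than the 2 equiv that full conversion to double product takes, so reagent is the limiting reagent. At violet's price I reckon that dawn stops with 34.9% of its substrate left and 54.9% as double product plus isomer.

That gives the sum, not the split. For the split I have violet's share falling from 96.1% at 30.0 s to 91.3% at 90.0 s, so I put noon, the coolest flask, highest.

The forecast says noon, with 89.5% for midnight, 98.7% for noon and 63% for dawn, where isomer “competes strongly once reagent runs out”.

The flasks give noon, with 91.1% for midnight, 99.0% for noon and 79.2% for dawn.

    substrate + reagent → single product + by-product (k = 0.0560 M⁻¹ s⁻¹, Ea = 44.0 kJ mol⁻¹)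
    reagent + single product → double product + by-product (k = 0.150 M⁻¹ s⁻¹, Ea = 67.0 kJ mol⁻¹)
    double product ⇌ isomer of the product (K = 0.840, k = 7.80 × 10⁻⁴ s⁻¹, Ea = 93.0 kJ mol⁻¹, ΔH = −56.0 kJ mol⁻¹)
    (constants at 70 °C)

In dawn, both reagent steps ran while reagent fell to 17.9% of its charge by 2.00 min and 4.76% by 4.00 min, and double product and isomer exchanged both ways alongside them, and the share at 4.00 min stands near the 77.8% that dawn's equilibrium constant of 0.285 gives and near the 77.8% that dawn shows at 40.0 min, with reagent at 0%. At that time dawn's substrate stands at 34.7% against my 34.9%, and its double product plus isomer at 54.7% against my 54.9%, while midnight, with reagent at 0%, holds substrate at 31.9%.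

Readings and results come from a simulation from invented constants; noise was put on by code.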